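**Retrosynthetic overview**
1. Target 27 ⇐ face-selective epoxidation of the Z ring alkene of diene acetate 26 (oxirane formed last); acetate from diol 25.
2. Nine-membered ring (formed second) ⇐ intramolecular C6–C7 alkylation of a β-keto sulfone by a neryl-type Z-allylic chloride; C8 methylidene by Wittig.
3. Cyclobutane (formed first, key step) ⇐ intramolecular alkoxyketene–alkene [2+2] tethered through the C14 oxygen (temporary oxane); SmI2 cuts the tether and TosMIC homologates the cyclobutanone.
4. Acyclic precursor 11 ⇐ C12–C13 union of a nerol-derived (2Z,6E)-allylic bromide with the dianion of a β-hydroxy sulfone made from methyl (R)-glycidate, which supplies C14.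

Assumption: the SMILES is taken literally, i.e. a cis-4,5-epoxide (1R,4R,5S,9S,11R,14R) on a Z-derived ring; methyl (R)-glycidate (made from L-serine) is bought.
Atom labels C1–C15 are the caryophyllane-type labels of the target: C1/C9 ring fusion, C4/C5 oxirane, C8 methylidene carbon, C10 cyclobutane CH2, C11 quaternary carbon, C12–C15 side chain.

**Route**

Step 1
Reactants: 1 nerol
Product: 2 (2Z)-1-(methoxymethoxy)-3,7-dimethylocta-2,6-diene
Conditions: MOMCl, i-Pr2NEt, CH2Cl2, 0 °C → rt
Reagents that add atoms: chloromethyl methyl ether COCCl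
Why: Base-mediated MOM etherification (Williamson type) masks the primary allylic alcohol without touching either alkene, so the Z geometry (future C4=C5) is kept and no stereocenter is formed.

Step 2
Reactants: 2 neryl MOM ether
Product: 3 (2E,6Z)-8-(methoxymethoxy)-2,6-dimethylocta-2,6-dien-1-ol
Conditions: SeO2 (cat.), t-BuOOH, salicylic acid (cat.), CH2Cl2, rt
Reagents that add atoms: tert-butyl hydroperoxide CC(C)(C)OO (terminal oxidant); selenium dioxide O=[Se]=O (catalytic oxygen carrier)
Why: Riley allylic oxidation (ene reaction then [2,3]-sigmatropic shift) is selective for the E-methyl of the electron-richer terminal alkene, the allylic-ether alkene being deactivated, and so fixes the E geometry of the future C1=C11 bond.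

Step 3
Reactants: 3 E-allylic alcohol
Product: 4 (2Z,6E)-8-bromo-1-(methoxymethoxy)-3,7-dimethylocta-2,6-diene
Conditions: CBr4, PPh3, CH2Cl2, −20 °C
Reagents that add atoms: carbon tetrabromide BrC(Br)(Br)Br
Why: Appel bromination converts the primary allylic alcohol to the bromide under neutral conditions without allylic transposition or loss of the acetal.

Step 4
Reactants: 5 methyl (2R)-oxirane-2-carboxylate
Product: 7 (2R)-2-[2-(methoxymethoxy)propan-2-yl]oxirane, via lithium alkoxide 6 (not isolated)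
Conditions: MeLi (2.1 equiv), THF, −78 °C; then MOMCl, −78 °C → rt
Reagents that add atoms: methyllithium [Li]C; chloromethyl methyl ether COCCl
Why: Double addition of MeLi to the ester is faster than epoxide opening at −78 °C and the tertiary lithium alkoxide is capped in the same flask as its MOM ether; the bought stereocenter (future C14) is not involved.

Step 5
Reactants: 7 MOM-protected epoxide
Product: 8 (2S)-3-(methoxymethoxy)-3-methyl-1-(phenylsulfonyl)butan-2-ol
Conditions: PhSO2Na, DMF–H2O, 80 °C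
Reagents that add atoms: sodium benzenesulfinate [Na+].[O-]S(=O)c1ccccc1
Why: SN2 opening of the terminal epoxide by the sulfur of the sulfinate at the unhindered CH2 leaves the carbinol center untouched (the descriptor becomes S only because sulfur raises the CIP rank of the CH2 group).

Step 6
Reactants: 8 β-hydroxy sulfone; 4 allylic bromide
Product: 10 (2Z,6E,10S)-1,11-bis(methoxymethoxy)-3,7,11-trimethyl-9-(phenylsulfonyl)dodeca-2,6-dien-10-ol (both epimers at the sulfone carbon), via sulfone dianion 9 (not isolated)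
Conditions: n-BuLi (2.1 equiv), THF–DMPU, −78 → −20 °C; then 4, −78 → −40 °C
Reagents that add atoms: none
Why: SN2 C-alkylation of the β-oxido α-sulfonyl carbanion by the primary allylic bromide forms C12–C13 without transposition; the oxido group is too poor a leaving group to eliminate and the new sulfone-bearing center is erased in the next step.

Step 7
Reactants: 10 coupled sulfone
Product: 11 (2Z,6E,10R)-1,11-bis(methoxymethoxy)-3,7,11-trimethyldodeca-2,6-dien-10-ol
Conditions: Na(Hg), Na2HPO4, MeOH–THF, −20 °C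
Reagents that add atoms: none
Why: Buffered sodium-amalgam reductive desulfonylation (electron-transfer C–S cleavage then protonation) removes the homoallylic sulfone, the free β-hydroxyl suppressing Julia-type elimination and both alkene geometries being preserved.

Step 8
Reactants: 11 secondary alcohol
Product: 12 {[(3R,6E,10Z)-2,12-bis(methoxymethoxy)-2,6,10-trimethyldodeca-6,10-dien-3-yl]oxy}acetic acid
Conditions: NaH (4 equiv), BrCH2CO2H, THF, 0 °C → reflux; aq. HCl to pH 3, 0 °C
Reagents that add atoms: bromoacetic acid OC(=O)CBr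
Why: Williamson etherification of the C14 alkoxide with bromoacetate installs the two-carbon ketene precursor, the acetal on the neighbouring tertiary oxygen being unable to migrate.

Step 9
Reactants: 12 alkoxyacetic acid
Product: 15 (1S,3R,6S,7S)-6-methyl-3-[2-(methoxymethoxy)propan-2-yl]-7-[(3Z)-5-(methoxymethoxy)-3-methylpent-3-en-1-yl]-2-oxabicyclo[4.2.0]octan-8-one, via acid chloride 13 (not isolated), via alkoxyketene 14 (not isolated)
Conditions: 1-chloro-N,N,2-trimethylprop-1-en-1-amine, CH2Cl2, 0 °C → rt; then slow addition to Et3N, toluene, 80 °C (0.01 M)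
Reagents that add atoms: none
Why: Intramolecular ketene–alkene [2+2] cycloaddition of an alkoxyketene: the carbonyl carbon (C9) bonds to the less substituted alkene carbon C1 and the oxygen-bearing carbon (C10) to C11 through a chair-like six-membered tether in which the CMe2OMOM group on C14 and the forming C10–C9 bond are both equatorial (2,6-cis oxane, angular methyl equatorial), so C14 dictates C11, while suprafacial addition to the E-alkene puts the C2 chain on C1 cis to the C11 methyl.

Step 10
Reactants: 15 bicyclic α-alkoxy cyclobutanone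
Product: 16 (2S,3R)-3-[(3R)-3-hydroxy-4-(methoxymethoxy)-4-methylpentyl]-2-[(3Z)-5-(methoxymethoxy)-3-methylpent-3-en-1-yl]-3-methylcyclobutan-1-one
Conditions: SmI2 (2.5 equiv), THF–MeOH, −78 °C
Reagents that add atoms: none
Why: Reduction of the α-alkoxy ketone by SmI2 (divalent samarium) gives a ketyl that expels the α-oxygen and a samarium enolate that is protonated at C10, which cuts the tether, erases the temporary C10 center and frees the C14 hydroxyl without epimerising C1.

Step 11
Reactants: 16 hydroxy cyclobutanone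
Product: 17 (2R,3R)-3-[(3R)-3-hydroxy-4-(methoxymethoxy)-4-methylpentyl]-2-[(3Z)-5-(methoxymethoxy)-3-methylpent-3-en-1-yl]-3-methylcyclobutane-1-carbonitrile (both epimers at the nitrile carbon)
Conditions: TosMIC, t-BuOK, EtOH (2 equiv), DME, 0 → 40 °C
Reagents that add atoms: p-toluenesulfonylmethyl isocyanide Cc1ccc(cc1)S(=O)(=O)C[N+]#[C-]
Why: Van Leusen reductive cyanation turns C=O into CH–C≡N with one added carbon (C8); C9 forms as an epimer mixture that is corrected thermodynamically in the next step.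

Step 12
Reactants: 17 nitrile
Product: 19 1-[(1S,2R,3R)-3-[(3R)-3-hydroxy-4-(methoxymethoxy)-4-methylpentyl]-2-[(3Z)-5-(methoxymethoxy)-3-methylpent-3-en-1-yl]-3-methylcyclobutyl]-2-(phenylsulfonyl)ethan-1-one, via enaminosulfone 18 (not isolated)
Conditions: PhSO2CH3, n-BuLi, THF, −78 → 0 °C; then 17, 0 °C → rt; 1 M HCl, THF, rt; DBU (cat.), CH2Cl2, rt
Reagents that add atoms: methyl phenyl sulfone CS(=O)(=O)c1ccccc1; water O
Why: Thorpe-type addition of the α-sulfonyl carbanion to the nitrile gives a conjugated enaminosulfone that hydrolyses to the β-keto sulfone (C7 added), and enolisation with DBU places the acyl group trans to the C1 chain, so C9 is set under thermodynamic control by C1.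

Step 13
Reactants: 19 bis-MOM β-keto sulfone
Product: 20 1-[(1S,2R,3R)-3-[(3R)-3,4-dihydroxy-4-methylpentyl]-2-[(3Z)-5-hydroxy-3-methylpent-3-en-1-yl]-3-methylcyclobutyl]-2-(phenylsulfonyl)ethan-1-one
Conditions: TMSOTf, 2,2′-bipyridyl, CH2Cl2, 0 °C → rt; then H2O
Reagents that add atoms: none
Why: Both MOM ethers are cleaved through bipyridinium methyl ether intermediates that water hydrolyses, a buffered non-protic acetal cleavage that spares the Z-allylic system, the ketone and the sulfone.

Step 14
Reactants: 20 triol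
Product: 22 1-[(1S,2R,3R)-2-[(3Z)-5-chloro-3-methylpent-3-en-1-yl]-3-[(3R)-3,4-dihydroxy-4-methylpentyl]-3-methylcyclobutyl]-2-(phenylsulfonyl)ethan-1-one, via allylic mesylate 21 (not isolated)
Conditions: MsCl (1.1 equiv), 2,4,6-collidine, LiCl, DMF, 0 °C
Reagents that add atoms: lithium chloride [Li+].[Cl-]
Why: Meyers–Collington chlorination mesylates only the primary allylic hydroxyl and displaces it in situ by chloride (SN2) with retention of the Z geometry, the hindered secondary and tertiary hydroxyls not reacting.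

Step 15
Reactants: 22 allylic chloride
Product: 23 (1R,4Z,9S,11R)-11-[(3R)-3,4-dihydroxy-4-methylpentyl]-4,11-dimethyl-7-(phenylsulfonyl)bicyclo[7.2.0]undec-4-en-8-one (both C7 epimers)
Conditions: Cs2CO3, DMF, 40 °C, syringe-pump addition to 0.003 M
Reagents that add atoms: none
Why: Intramolecular SN2 C-alkylation of the soft, doubly stabilised β-keto sulfone anion by the allylic chloride under high dilution closes the nine-membered ring at C6–C7, the Z-alkene and the trans-cyclobutane pre-organising the chain and the new C7 center being removed next.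

Step 16
Reactants: 23 cyclic α-sulfonyl ketone
Product: 24 (1R,4Z,9S,11R)-11-[(3R)-3,4-dihydroxy-4-methylpentyl]-4,11-dimethylbicyclo[7.2.0]undec-4-en-8-one
Conditions: Al(Hg), THF–H2O 9:1, 0 °C → rt
Reagents that add atoms: none
Why: Electron-transfer desulfonylation of the α-sulfonyl ketone by aluminium amalgam gives the ring ketone, whose trans ring fusion (C9 is alpha to the carbonyl) is the thermodynamically preferred one.

Step 17
Reactants: 24 nine-membered ketone
Product: 25 (3R)-2-methyl-5-[(1R,4Z,9S,11R)-4,11-dimethyl-8-methylidenebicyclo[7.2.0]undec-4-en-11-yl]pentane-2,3-diol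
Conditions: Ph3PCH3Br, t-BuOK (excess), THF–toluene, rt → 70 °C
Reagents that add atoms: methyltriphenylphosphonium bromide C[P+](c1ccccc1)(c1ccccc1)c1ccccc1.[Br-]
Why: Wittig methylenation of the ring ketone installs the exocyclic methylidene, the two hydroxyls merely consuming base as spectator alkoxides.

Step 18
Reactants: 25 diene diol
Product: 26 (3R)-2-hydroxy-2-methyl-5-[(1R,4Z,9S,11R)-4,11-dimethyl-8-methylidenebicyclo[7.2.0]undec-4-en-11-yl]pentan-3-yl acetate
Conditions: Ac2O, DMAP (cat.), pyridine, CH2Cl2, 0 °C → rt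
Reagents that add atoms: acetic anhydride CC(=O)OC(C)=O
Why: DMAP-catalysed acylation is selective for the secondary C14 hydroxyl over the tertiary C15 hydroxyl.

Step 19
Reactants: 26 diene acetate
Product: 27 (3R)-2-hydroxy-2-methyl-5-[(1R,4R,6S,10S,12R)-4,12-dimethyl-9-methylidene-5-oxatricyclo[8.2.0.0(4,6)]dodecan-12-yl]pentan-3-yl acetate (target)
Conditions: mCPBA (1.05 equiv), CH2Cl2, −20 → 0 °C; aq. NaHCO3 wash
Reagents that add atoms: 3-chloroperoxybenzoic acid OOC(=O)c1cccc(Cl)c1
Why: Prilezhaev epoxidation selects the trisubstituted ring alkene over the 1,1-disubstituted one and adds syn from the face anti to the quaternary C11 (syn to H-1), the same C4 facial preference that turns caryophyllene into its oxide, giving the cis-oxirane 4R,5S with the minor face isomer removed by chromatography.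

**Compound list**
1 | nerol, (2Z)-3,7-dimethylocta-2,6-dien-1-ol | CC(C)=CCC/C(C)=C\CO | starting material
2 | (2Z)-1-(methoxymethoxy)-3,7-dimethylocta-2,6-diene | CC(C)=CCC/C(C)=C\COCOC | intermediate
3 | (2E,6Z)-8-(methoxymethoxy)-2,6-dimethylocta-2,6-dien-1-ol | OC/C(C)=C/CC/C(C)=C\COCOC | intermediate
4 | (2Z,6E)-8-bromo-1-(methoxymethoxy)-3,7-dimethylocta-2,6-diene | BrC/C(C)=C/CC/C(C)=C\COCOC | intermediate
5 | methyl (2R)-oxirane-2-carboxylate (methyl (R)-glycidate) | COC(=O)[C@H]1CO1 | starting material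
6 | lithium 2-[(2R)-oxiran-2-yl]propan-2-olate | [Li+].CC(C)([O-])[C@H]1CO1 | intermediate
7 | (2R)-2-[2-(methoxymethoxy)propan-2-yl]oxirane | COCOC(C)(C)[C@H]1CO1 | intermediate
8 | (2S)-3-(methoxymethoxy)-3-methyl-1-(phenylsulfonyl)butan-2-ol | COCOC(C)(C)[C@H](O)CS(=O)(=O)c1ccccc1 | intermediate
9 | O,C-dilithio dianion of 8 | [Li+].[Li+].COCOC(C)(C)[C@H]([O-])[CH-]S(=O)(=O)c1ccccc1 | intermediate
10 | (2Z,6E,10S)-1,11-bis(methoxymethoxy)-3,7,11-trimethyl-9-(phenylsulfonyl)dodeca-2,6-dien-10-ol, both epimers at the sulfone carbon | COCOC(C)(C)[C@H](O)C(C/C(C)=C/CC/C(C)=C\COCOC)S(=O)(=O)c1ccccc1 | intermediate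
11 | (2Z,6E,10R)-1,11-bis(methoxymethoxy)-3,7,11-trimethyldodeca-2,6-dien-10-ol | COCOC(C)(C)[C@H](O)CC/C(C)=C/CC/C(C)=C\COCOC | intermediate
12 | {[(3R,6E,10Z)-2,12-bis(methoxymethoxy)-2,6,10-trimethyldodeca-6,10-dien-3-yl]oxy}acetic acid | COCOC(C)(C)[C@H](OCC(O)=O)CC/C(C)=C/CC/C(C)=C\COCOC | intermediate
13 | acid chloride of 12 | COCOC(C)(C)[C@H](OCC(Cl)=O)CC/C(C)=C/CC/C(C)=C\COCOC | intermediate
14 | alkoxyketene from 13 (O–CH=C=O on the C14 oxygen) | COCOC(C)(C)[C@H](OC=C=O)CC/C(C)=C/CC/C(C)=C\COCOC | intermediate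
15 | (1S,3R,6S,7S)-6-methyl-3-[2-(methoxymethoxy)propan-2-yl]-7-[(3Z)-5-(methoxymethoxy)-3-methylpent-3-en-1-yl]-2-oxabicyclo[4.2.0]octan-8-one | COCOC(C)(C)[C@H]1CC[C@@]2(C)[C@H](CC/C(C)=C\COCOC)C(=O)[C@H]2O1 | intermediate
16 | (2S,3R)-3-[(3R)-3-hydroxy-4-(methoxymethoxy)-4-methylpentyl]-2-[(3Z)-5-(methoxymethoxy)-3-methylpent-3-en-1-yl]-3-methylcyclobutan-1-one | COCOC(C)(C)[C@H](O)CC[C@]1(C)CC(=O)[C@H]1CC/C(C)=C\COCOC | intermediate
17 | (2R,3R)-3-[(3R)-3-hydroxy-4-(methoxymethoxy)-4-methylpentyl]-2-[(3Z)-5-(methoxymethoxy)-3-methylpent-3-en-1-yl]-3-methylcyclobutane-1-carbonitrile, both C1 epimers | COCOC(C)(C)[C@H](O)CC[C@]1(C)CC(C#N)[C@H]1CC/C(C)=C\COCOC | intermediate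
18 | 1-amino-1-cyclobutyl-2-(phenylsulfonyl)ethene (enaminosulfone) derived from 17 | COCOC(C)(C)[C@H](O)CC[C@]1(C)CC(C(N)=CS(=O)(=O)c2ccccc2)[C@H]1CC/C(C)=C\COCOC | intermediate
19 | 1-[(1S,2R,3R)-3-[(3R)-3-hydroxy-4-(methoxymethoxy)-4-methylpentyl]-2-[(3Z)-5-(methoxymethoxy)-3-methylpent-3-en-1-yl]-3-methylcyclobutyl]-2-(phenylsulfonyl)ethan-1-one | COCOC(C)(C)[C@H](O)CC[C@]1(C)C[C@H](C(=O)CS(=O)(=O)c2ccccc2)[C@H]1CC/C(C)=C\COCOC | intermediate
20 | 1-[(1S,2R,3R)-3-[(3R)-3,4-dihydroxy-4-methylpentyl]-2-[(3Z)-5-hydroxy-3-methylpent-3-en-1-yl]-3-methylcyclobutyl]-2-(phenylsulfonyl)ethan-1-one | CC(C)(O)[C@H](O)CC[C@]1(C)C[C@H](C(=O)CS(=O)(=O)c2ccccc2)[C@H]1CC/C(C)=C\CO | intermediate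
21 | primary allylic methanesulfonate of 20 | CC(C)(O)[C@H](O)CC[C@]1(C)C[C@H](C(=O)CS(=O)(=O)c2ccccc2)[C@H]1CC/C(C)=C\COS(C)(=O)=O | intermediate
22 | 1-[(1S,2R,3R)-2-[(3Z)-5-chloro-3-methylpent-3-en-1-yl]-3-[(3R)-3,4-dihydroxy-4-methylpentyl]-3-methylcyclobutyl]-2-(phenylsulfonyl)ethan-1-one | CC(C)(O)[C@H](O)CC[C@]1(C)C[C@H](C(=O)CS(=O)(=O)c2ccccc2)[C@H]1CC/C(C)=C\CCl | intermediate
23 | (1R,4Z,9S,11R)-11-[(3R)-3,4-dihydroxy-4-methylpentyl]-4,11-dimethyl-7-(phenylsulfonyl)bicyclo[7.2.0]undec-4-en-8-one, both C7 epimers | CC(C)(O)[C@H](O)CC[C@]1(C)C[C@H]2[C@H]1CC/C(C)=C\CC(S(=O)(=O)c1ccccc1)C2=O | intermediate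
24 | (1R,4Z,9S,11R)-11-[(3R)-3,4-dihydroxy-4-methylpentyl]-4,11-dimethylbicyclo[7.2.0]undec-4-en-8-one | CC(C)(O)[C@H](O)CC[C@]1(C)C[C@H]2[C@H]1CC/C(C)=C\CCC2=O | intermediate
25 | (3R)-2-methyl-5-[(1R,4Z,9S,11R)-4,11-dimethyl-8-methylidenebicyclo[7.2.0]undec-4-en-11-yl]pentane-2,3-diol | CC(C)(O)[C@H](O)CC[C@]1(C)C[C@H]2[C@H]1CC/C(C)=C\CCC2=C | intermediate
26 | (3R)-2-hydroxy-2-methyl-5-[(1R,4Z,9S,11R)-4,11-dimethyl-8-methylidenebicyclo[7.2.0]undec-4-en-11-yl]pentan-3-yl acetate | CC(C)(O)[C@H](OC(C)=O)CC[C@]1(C)C[C@H]2[C@H]1CC/C(C)=C\CCC2=C | intermediate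
27 | CNP0157071.2, (3R)-2-hydroxy-2-methyl-5-[(1R,4R,6S,10S,12R)-4,12-dimethyl-9-methylidene-5-oxatricyclo[8.2.0.0(4,6)]dodecan-12-yl]pentan-3-yl acetate | C=C1CC[C@@H]2O[C@]2(C)CC[C@@H]2[C@@H]1C[C@@]2(C)CC[C@@H](OC(C)=O)C(C)(C)O | target

**Step count and risks**

Total step count: 19. Longest linear sequence: 17 steps (nerol to target, steps 1–3 and 6–19).

Most likely to fail, first: step 9. The six-membered tether makes the alkoxyketene cycloaddition slower than the five-membered cases, ketene dimerisation can compete, and the face selectivity is a prediction from a chair model. The fallback replaces the ketene by a keteniminium ion, which reacts at lower temperature through a tighter transition state. It sets out from 11: O-alkylation with 2-chloro-N,N-dimethylacetamide (NaH, THF) gives the N,N-dimethyl alkoxyacetamide F1. Tf2O and 2,4,6-collidine in 1,2-dichloroethane (0 °C → rt) convert it into the keteniminium triflate F2, which closes by intramolecular [2+2] to the cyclobutaniminium triflate F3. Aqueous NaHCO3 hydrolysis comes back to the route at 15.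

Second: step 15. Nine-membered ring closure by direct SN2 can lose to oligomerisation or O-alkylation. The fallback changes the ring closure to a palladium π-allyl alkylation. It sets out from 20: methyl chloroformate and pyridine (CH2Cl2, −20 °C) give the primary allylic methyl carbonate F4. Pd(PPh3)4 (zerovalent palladium) with dppe in THF at 65 °C under high dilution ionises it, and the β-keto sulfone, deprotonated by the methoxide released, attacks the primary terminus (Tsuji–Trost cyclisation). This comes back at 23.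

Third: step 19. The face selectivity of peracid attack on the Z ring alkene rests on analogy with caryophyllene and may be modest or reversed. The fallback inverts the facial outcome through a halohydrin. It sets out from 25: NBS in aqueous THF at 0 °C gives the trans-bromohydrin F5 (bromine at C5 from the face the peracid prefers, hydroxyl at C4 anti). K2CO3 in MeOH closes it with inversion at C5 to the epoxy diol F6, whose oxygen lies on the face opposite to direct epoxidation. Ac2O, DMAP and pyridine then acetylate the C14 hydroxyl and come back at 27.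

**Further compounds**
F1 | step 9 | 2-{[(3R,6E,10Z)-2,12-bis(methoxymethoxy)-2,6,10-trimethyldodeca-6,10-dien-3-yl]oxy}-N,N-dimethylacetamide | COCOC(C)(C)[C@H](OCC(=O)N(C)C)CC/C(C)=C/CC/C(C)=C\COCOC
F2 | step 9 | keteniminium triflate from F1 (O–CH=C=N+Me2 on the C14 oxygen) | COCOC(C)(C)[C@H](OC=C=[N+](C)C)CC/C(C)=C/CC/C(C)=C\COCOC.[O-]S(=O)(=O)C(F)(F)F
F3 | step 9 | N,N-dimethyliminium triflate of ketone 15 | COCOC(C)(C)[C@H]1CC[C@@]2(C)[C@H](CC/C(C)=C\COCOC)C(=[N+](C)C)[C@H]2O1.[O-]S(=O)(=O)C(F)(F)F
F4 | step 15 | primary allylic methyl carbonate of 20 | CC(C)(O)[C@H](O)CC[C@]1(C)C[C@H](C(=O)CS(=O)(=O)c2ccccc2)[C@H]1CC/C(C)=C\COC(=O)OC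
F5 | step 19 | (4R,5R)-5-bromo-4-hydroxy bromohydrin of 25 (caryophyllane labels) | C=C1CC[C@@H](Br)[C@](C)(O)CC[C@@H]2[C@@H]1C[C@@]2(C)CC[C@@H](O)C(C)(C)O
F6 | step 19 | 14-deacetyl target (4R,5S-epoxy diol) | C=C1CC[C@@H]2O[C@]2(C)CC[C@@H]2[C@@H]1C[C@@]2(C)CC[C@@H](O)C(C)(C)O
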